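If you have to choose between epsilon and delta within the hour, fold each recipe into one number.

all flasks: racemization catalyst 0.21 mol%

| flask | left-handed substrate | right-handed substrate | reagent | remark | time |
|---|---|---|---|---|---|
| teal | 0.028 M | 0.028 M | 2 equiv | run made earlier |  |
| blue | 0.044 M | 0.044 M | 2 equiv | run made earlier |  |
| epsilon | 0.020 M | 0.020 M | 2.00 equiv |  | 8.0 d |
| delta | 0.020 M | 0.020 M | 2.00 equiv |  | 2.0 d |

- teal (time / d: right-handed substrate / %, left-handed substrate / %, left-handed product / %): 0.625: 44, 42, 10; 1.25: 44, 29, 19; 2.50: 40, 24, 30; 4.00: 35, 17, 31; 8.00: 26, 12, 41
- blue (time / d: right-handed substrate / %, left-handed substrate / %, left-handed product / %): 0.625: 43, 33, 13; 2.08: 35, 20, 27; 4.00: 29, 12, 37; 6.00: 24, 8, 41; 8.00: 24, 3, 47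

(readings scatter by 2 percentage points)

- the flask that ends with the higher excess of right-handed substrate over left-handed substrate among what is left of the two, or "neither" when 2 percentage points or less lies between them (epsilon / delta / neither)
- excess of right-handed substrate over left-handed substrate among what is left of the two at the end, epsilon
- excess of right-handed substrate over left-handed substrate among what is left of the two at the end, delta

- reagent is single-handed; left-handed substrate and right-handed substrate are mirror images of each other, charged as a racemate, each of them at the stated concentration
- an excess is the difference of the two amounts in percent of their sum
- an excess is below zero if the other one leads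
- the handed part of reagent does not stay in what it makes, so the products of the two hands are mirror images too

In blue at 4.00 d, the right-handed substrate reads 29% and the left-handed substrate 12%, so the reagent appears to take the left-handed substrate faster: a kinetic resolution. Freeze the reagent at its charge and set the racemization catalyst aside, and each hand decays in a pseudo-first-order way. The logarithm of the right-handed fraction over the left-handed fraction then grows in proportion to reagent charge times time. That logarithm, here 0.882, is the resolution number: it says how far the two hands have been pulled apart, and its exponential is their ratio, from which the excess follows.

Scaling blue's value by reagent charge times time gives epsilon 0.802 and delta 0.201, which means excesses of 38.1% and 9.99%.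

Is one number enough? Not quite. For teal at 2.50 d it predicts 0.351, but the reading gives 0.511, which is higher. Scaling from that earlier teal reading instead puts delta at 14.5%. So I expect epsilon near 38.1% and delta between 9.99% and 14.5%, with epsilon ahead either way.

The forecast says epsilon, with 37% and 16%, on the ground that “the natural clock is concentration × time”. Its delta lies just above my range.

The flasks give 38.5% for epsilon and 13.9% for delta, so epsilon ends higher.

    reagent + left-handed substrate → left-handed product (k = 7.80 × 10⁻⁵ M⁻¹ s⁻¹)
    reagent + right-handed substrate → right-handed product (k = 2.70 × 10⁻⁵ M⁻¹ s⁻¹)
    left-handed substrate + racemization catalyst ⇌ right-handed substrate + racemization catalyst, rate k3*[racemization catalyst]*[left-handed substrate] forward; the back reaction follows from the equilibrium constant (k = 0.0540 M⁻¹ s⁻¹)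
    2 racemization catalyst → spent catalyst A (k = 0.430 M⁻¹ s⁻¹)
    reagent + racemization catalyst → spent catalyst B (k = 6.80 × 10⁻⁵ M⁻¹ s⁻¹)

With each setting moved alone by a factor of 1.3 up or down, the largest shifts in delta's excess rank reagent (4.2 points), then time (3.3 points), then racemization catalyst (0.083 points), and the first two are factors of the resolution number. Take delta's neighbour with 0.500 equiv of reagent at the same time: its number is 0.0501, a quarter of delta's, predicting an excess of 2.50%. That flask gives 3.40%, also a quarter of delta's, with 5.38% of left-handed product.

The earlier runs and the new flask are calculated from invented constants, and the scatter is random.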